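**Plan**

1. Retrosynthesis: C1′–Cl and C4–Br are each cut to an alcohol (substitution with inversion), C1′–C2′ is cut back to a ring ester, and the ring bonds C2–C3 and C1–C6 are cut together as a [4+2] cycloreversion. This gives a 2-silyloxy diene (ring C3–C6) and methyl 3-bromopropiolate (C2, C1, C1′).
2. Enabling feature: the cyclohexene ring itself. Its C1=C2 double bond lies between quaternary C3 and C6H2, C2 already carries Br, and the heteroatom-bearing carbons C4 (ring) and C1′ (on C1) stand 1,4 across the ring, which is the pattern a 2-oxygenated diene and an ynoate give. Quaternary C3 blocks aromatisation of the adduct.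
3. Forward order: diene and bromoalkynoate are made separately; one cycloaddition forms the only ring, the quaternary carbon and the tetrasubstituted vinyl bromide. Then C4=O → 4R-Br, ester → bromomethyl ketone (C2′ joined), and finally 1′S-Cl.
4. Stereochemistry: both stereocentres come from ketone reductions with the same (R)-oxazaborolidine catalyst (catalyst control), each followed by an invertive substitution (4S-OH → 4R-Br; 1′R-OH → 1′S-Cl).

Key step: step 4

Assumption: locants follow the target name (4R)-2,4-dibromo-1-[(1S)-2-bromo-1-chloroethyl]-3,3-dimethylcyclohex-1-ene (side chain C1′, C2′), and racemic 4-methylpent-1-en-3-ol and methyl propiolate are taken as the commercial starting materials.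

**Route**

Step 1
Reactants: 1 4-methylpent-1-en-3-ol (racemic, CH2=CH–CH(OH)–CH(CH3)2)
Product: 2 4-methylpent-1-en-3-one (isopropyl vinyl ketone)
Conditions: activated MnO2, CH2Cl2, rt; kept cold with a trace of BHT and used promptly
Reagents that add atoms: none
Why: Allylic alcohol oxidation with MnO2 is neutral and selective for the allylic carbinol, so the polymerisable vinyl ketone should form without Michael addition.

Step 2
Reactants: 2 4-methylpent-1-en-3-one
Product: 3 tert-butyl(dimethyl)[(4-methylpenta-1,3-dien-3-yl)oxy]silane, CH2=CH–C(OTBS)=C(CH3)2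
Conditions: TBSOTf, Et3N, Et2O, 0 °C → rt
Reagents that add atoms: tert-butyldimethylsilyl trifluoromethanesulfonate, CC(C)(C)[Si](C)(C)OS(=O)(=O)C(F)(F)F
Why: Soft enolisation (silyl dienol ether formation) can only remove the isopropyl methine proton because the other α-carbon is vinylic, so the 2-silyloxy diene with a dimethyl-substituted terminus should form regiospecifically.

Step 3
Reactants: 4 methyl prop-2-ynoate (methyl propiolate)
Product: 5 methyl 3-bromoprop-2-ynoate
Conditions: NBS, AgNO3 (cat.), acetone, rt
Reagents that add atoms: N-bromosuccinimide, O=C1CCC(=O)N1Br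
Why: Silver-catalysed electrophilic bromination of the terminal alkyne C–H (AgNO3/NBS alkyne bromination) gives the 1-bromoalkyne and leaves the ester untouched.

Step 4
Reactants: 3 tert-butyl(dimethyl)[(4-methylpenta-1,3-dien-3-yl)oxy]silane, 5 methyl 3-bromoprop-2-ynoate
Product: 7 methyl 2-bromo-3,3-dimethyl-4-oxocyclohex-1-ene-1-carboxylate, via silyl enol ether cycloadduct 6 (not isolated)
Conditions: toluene, BHT (trace), 100 °C, sealed tube; then 1 M HCl, THF, 0 °C → rt
Reagents that add atoms: none
Why: Thermal normal-electron-demand Diels–Alder reaction: the s-cis diene 3 (ring C3–C6) and the alkyne of 5 combine in a concerted, asynchronous [4+2] transition state to give the 1,4-cyclohexadiene 6, whose silyl enol ether is then hydrolysed to the C4 ketone. The closest known reaction type is the cycloaddition of 2-silyloxy-1,3-dienes with alkynoates and 3-halopropiolates, including dienes with a fully substituted silyloxy-bearing terminus that create quaternary carbons. The six-membered ring is closed by the intermolecular cycloaddition itself, both ring bonds (C2–C3 and C1–C6) forming in one suprafacial event, so no separate ring-closure mode applies. No stereocentre is formed, since C3 carries two methyl groups and the dienophile is an alkyne, so no facial control is needed. The step needs regioselectivity: the silyloxy group on C4 makes the dimethyl-bearing terminus C3 the nucleophilic end of the diene, and this end bonds to the electrophilic β-carbon of the ynoate, the one that carries bromine, giving the 1,4 ("para") arrangement of C4–O and C1–CO2Me. Aromatisation of the adduct is impossible because C3 is quaternary, and the bromoalkyne and ester should survive the neutral thermal conditions.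

Step 5
Reactants: 7 methyl 2-bromo-3,3-dimethyl-4-oxocyclohex-1-ene-1-carboxylate
Product: 8 methyl (4S)-2-bromo-4-hydroxy-3,3-dimethylcyclohex-1-ene-1-carboxylate
Conditions: (R)-Me-CBS oxazaborolidine (C18H20BNO, cat.), BH3·SMe2, THF, −20 °C; MeOH quench
Reagents that add atoms: none
Why: Corey–Bakshi–Shibata reduction, in which the catalyst–borane complex binds the ketone with the quaternary C3 side as the large group and the C5 methylene as the small one, so that the (R)-catalyst should deliver hydride to the face that makes C4 S, while the conjugated ester and the vinyl bromide are inert to borane at this temperature.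

Step 6
Reactants: 8 methyl (4S)-2-bromo-4-hydroxy-3,3-dimethylcyclohex-1-ene-1-carboxylate
Product: 10 methyl (4R)-2,4-dibromo-3,3-dimethylcyclohex-1-ene-1-carboxylate, via secondary triflate 9 (not isolated)
Conditions: Tf2O, 2,6-lutidine, CH2Cl2, −78 → −30 °C; then Bu4NBr, toluene, −30 °C → rt
Reagents that add atoms: tetrabutylammonium bromide, CCCC[N+](CCCC)(CCCC)CCCC.[Br-] (Tf2O, O=S(=O)(OS(=O)(=O)C(F)(F)F)C(F)(F)F, adds atoms only to intermediate 9)
Why: Invertive SN2 displacement of a secondary triflate by soluble bromide (sulfonate displacement) should convert 4S-OH into 4R-Br, with the low temperature, the non-polar medium and the electron-poor C1=C2 double bond (a poor homoallylic participant) chosen to keep the substitution bimolecular at this neopentyl-type carbon.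

Step 7
Reactants: 10 methyl (4R)-2,4-dibromo-3,3-dimethylcyclohex-1-ene-1-carboxylate
Product: 11 (4R)-2,4-dibromo-1-(1-methoxyethenyl)-3,3-dimethylcyclohex-1-ene
Conditions: Cp2TiMe2, toluene, 70 °C, dark; filtration through basic alumina
Reagents that add atoms: dimethyltitanocene Cp2TiMe2, C[Ti](C)(C1C=CC=C1)C1C=CC=C1 (delivers the CH2 carbon)
Why: Petasis methylenation of the ester carbonyl (titanocene methylidene, [2+2] then retro-[2+2]) gives the methyl enol ether under non-basic, non-nucleophilic conditions that should leave the alkyl bromide, the vinyl bromide and the C4 stereocentre untouched.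

Step 8
Reactants: 11 (4R)-2,4-dibromo-1-(1-methoxyethenyl)-3,3-dimethylcyclohex-1-ene
Product: 12 2-bromo-1-[(4R)-2,4-dibromo-3,3-dimethylcyclohex-1-en-1-yl]ethan-1-one
Conditions: NBS, THF/H2O (4:1), 0 °C
Reagents that add atoms: N-bromosuccinimide, O=C1CCC(=O)N1Br; water, O (carbonyl oxygen)
Why: Electrophilic bromination of the enol ether at its terminal CH2 followed by hydrolysis of the oxocarbenium ion (bromoketone synthesis from enol ethers with NBS/water) should give the bromomethyl ketone regiospecifically, the tetrasubstituted bromoalkene being too electron-poor to react.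

Step 9
Reactants: 12 2-bromo-1-[(4R)-2,4-dibromo-3,3-dimethylcyclohex-1-en-1-yl]ethan-1-one
Product: 13 (1R)-2-bromo-1-[(4R)-2,4-dibromo-3,3-dimethylcyclohex-1-en-1-yl]ethan-1-ol
Conditions: (R)-Me-CBS oxazaborolidine (C18H20BNO, cat.), BH3·SMe2, toluene/THF, −30 °C; MeOH, then aq NH4Cl (no base)
Reagents that add atoms: none
Why: Corey–Bakshi–Shibata reduction in which the bulky 2-bromocycloalkenyl group acts as the large substituent and CH2Br as the small one, as with α-bromo aryl ketones, so that the (R)-catalyst should set C1′ as R independently of the remote C4 centre.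

Step 10
Reactants: 13 (1R)-2-bromo-1-[(4R)-2,4-dibromo-3,3-dimethylcyclohex-1-en-1-yl]ethan-1-ol
Product: 15 (4R)-2,4-dibromo-1-[(1S)-2-bromo-1-chloroethyl]-3,3-dimethylcyclohex-1-ene, via alkoxyphosphonium chloride 14 (not isolated)
Conditions: PPh3, NCS, CH2Cl2, −20 °C → rt
Reagents that add atoms: N-chlorosuccinimide, O=C1CCC(=O)N1Cl (PPh3, c1ccc(cc1)P(c1ccccc1)c1ccccc1, adds atoms only to intermediate 14)
Why: Appel-type chlorination, in which chloride displaces the alkoxyphosphonium group with inversion (1′R-OH → 1′S-Cl) under neutral, non-ionising conditions chosen to favour direct SN2 over participation of the C2′ bromine, while SN2′ attack is blocked because the distal alkene carbon C2 is fully substituted and flanked by quaternary C3.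

**Compound list**

1 | 4-methylpent-1-en-3-ol (racemic) | C=CC(O)C(C)C | starting material
2 | 4-methylpent-1-en-3-one | C=CC(=O)C(C)C | intermediate
3 | tert-butyl(dimethyl)[(4-methylpenta-1,3-dien-3-yl)oxy]silane | C=CC(O[Si](C)(C)C(C)(C)C)=C(C)C | intermediate
4 | methyl prop-2-ynoate | C#CC(=O)OC | starting material
5 | methyl 3-bromoprop-2-ynoate | BrC#CC(=O)OC | intermediate
6 | methyl 2-bromo-4-[(tert-butyldimethylsilyl)oxy]-3,3-dimethylcyclohexa-1,4-diene-1-carboxylate | COC(=O)C1=C(Br)C(C)(C)C(O[Si](C)(C)C(C)(C)C)=CC1 | intermediate
7 | methyl 2-bromo-3,3-dimethyl-4-oxocyclohex-1-ene-1-carboxylate | COC(=O)C1=C(Br)C(C)(C)C(=O)CC1 | intermediate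
8 | methyl (4S)-2-bromo-4-hydroxy-3,3-dimethylcyclohex-1-ene-1-carboxylate | CC1(C)C(Br)=C(C(=O)OC)CC[C@@H]1O | intermediate
9 | methyl (4S)-2-bromo-3,3-dimethyl-4-[(trifluoromethanesulfonyl)oxy]cyclohex-1-ene-1-carboxylate | CC1(C)C(Br)=C(C(=O)OC)CC[C@@H]1OS(=O)(=O)C(F)(F)F | intermediate
10 | methyl (4R)-2,4-dibromo-3,3-dimethylcyclohex-1-ene-1-carboxylate | CC1(C)C(Br)=C(C(=O)OC)CC[C@H]1Br | intermediate
11 | (4R)-2,4-dibromo-1-(1-methoxyethenyl)-3,3-dimethylcyclohex-1-ene | CC1(C)C(Br)=C(C(=C)OC)CC[C@H]1Br | intermediate
12 | 2-bromo-1-[(4R)-2,4-dibromo-3,3-dimethylcyclohex-1-en-1-yl]ethan-1-one | CC1(C)C(Br)=C(C(=O)CBr)CC[C@H]1Br | intermediate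
13 | (1R)-2-bromo-1-[(4R)-2,4-dibromo-3,3-dimethylcyclohex-1-en-1-yl]ethan-1-ol | CC1(C)C(Br)=C([C@@H](O)CBr)CC[C@H]1Br | intermediate
14 | {(1R)-2-bromo-1-[(4R)-2,4-dibromo-3,3-dimethylcyclohex-1-en-1-yl]ethoxy}triphenylphosphonium chloride | CC1(C)C(Br)=C([C@@H](O[P+](c2ccccc2)(c2ccccc2)c2ccccc2)CBr)CC[C@H]1Br.[Cl-] | intermediate
15 | (4R)-2,4-dibromo-1-[(1S)-2-bromo-1-chloroethyl]-3,3-dimethylcyclohex-1-ene | CC1(C)C(Br)=C([C@H](Cl)CBr)CC[C@H]1Br | target

**Step count and risks**

Total steps: 10. Longest linear sequence: 9 steps (1 → 15 through steps 1, 2 and 4–10); step 3 makes the second cycloaddition partner.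

Steps most likely to fail:

Step 6. The neopentyl-type triflate may ionise before bromide attacks. Methyl migration from C3, loss of a C5 proton, or simple E2 elimination would then replace the invertive substitution. The fallback sets out again from alcohol 8 and changes the way the C–O bond is broken: deoxybromination through an alkoxyphosphonium ion (CBr4, P(n-Oct)3, toluene, 70 °C, Appel-type). Here the leaving group is a neutral phosphine oxide expelled only as bromide attacks from the rear, so no free ionisable sulfonate is ever present. It comes back to the route at bromide 10 and makes no new compound (F0).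

Step 10. The neighbouring C2′ bromine may take part in the departure of the activated oxygen. Chloride would then open a bromonium ion, giving retention at C1′ or a 1,2-shift of bromine instead of clean inversion. The fallback accepts that pathway and sets out from ketone 12. Reduction with the enantiomeric (S)-Me-CBS oxazaborolidine (C18H20BNO) and BH3·SMe2 should give (1S)-2-bromo-1-[(4R)-2,4-dibromo-3,3-dimethylcyclohex-1-en-1-yl]ethan-1-ol F1. Treatment with SOCl2 in 1,4-dioxane without base should then deliver chloride with retention, both by internal return from the chlorosulfite and by opening of the bromonium ion at the allylic carbon. It comes back to the route at target 15.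

Step 4. Steric crowding at the dimethyl-bearing diene terminus may slow the cycloaddition, erode its regioselectivity, or divert the silyl enol ether into stepwise addition–elimination at the bromoalkyne. The fallback builds the same ring without a cycloaddition and sets out from vinyl ketone 2. Michael addition of dimethyl malonate (NaOMe cat., MeOH) should give dimethyl 2-(4-methyl-3-oxopentyl)propanedioate F2. Claisen-type ring closure of the isopropyl ketone enolate onto one malonate ester (NaOMe, MeOH, reflux) should give methyl 3,3-dimethyl-2,4-dioxocyclohexane-1-carboxylate F3. Deoxybromination of its enolised β-keto ester with Ph3PBr2 and Et3N in CH2Cl2 should give the β-bromo enoate, and the route is rejoined at keto ester 7.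

Further compounds
F0 | step 6 | none | none
F1 | step 10 | (1S)-2-bromo-1-[(4R)-2,4-dibromo-3,3-dimethylcyclohex-1-en-1-yl]ethan-1-ol | CC1(C)C(Br)=C([C@H](O)CBr)CC[C@H]1Br
F2 | step 4 | dimethyl 2-(4-methyl-3-oxopentyl)propanedioate | COC(=O)C(CCC(=O)C(C)C)C(=O)OC
F3 | step 4 | methyl 3,3-dimethyl-2,4-dioxocyclohexane-1-carboxylate | COC(=O)C1CCC(=O)C(C)(C)C1=O
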